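The benzene ring of the target carries only two substituents, the CH2CH2CO2C19H39 chain on C1 and the hydroxyl on C4, so it is disconnected into a 2-substituted buta-1,3-diene (C6, C1, C2, C3, with the propanoate chain on C1) and a two-carbon alkyne (C4, C5) whose boron on C4 stands in for the phenolic oxygen. A cobalt-catalysed [4+2] cycloaddition forms the C3–C4 and C5–C6 bonds in one operation and delivers the complete carbocycle as a 1,4-cyclohexadiene with the para pattern in place. The precursor is the nonadecyl ester of 4-methylidenehex-5-enoic acid, made from pent-4-ynoic acid by esterification and ene–yne metathesis with ethylene; dehydrogenation and C–B oxidation finish the synthesis.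

Key step: step 3

Remark: the target has no stereocentre and no stereogenic double bond, and its alkyl group is the unbranched C19 chain. Ring carbons are numbered C1 (chain-bearing) to C6, with oxygen on C4.

Step 1
Reactants: 1 pent-4-ynoic acid; 2 nonadecan-1-ol
Product: 3 nonadecyl pent-4-ynoate
Conditions: 1 (1.2 equiv), p-TsOH·H2O (5 mol%), toluene, reflux, Dean–Stark; aq. NaHCO3 wash
Reagents that add atoms: none
Why: Fischer esterification driven to completion by azeotropic removal of water; the terminal alkyne is inert to catalytic sulfonic acid and the excess of the water-soluble acid 1 is removed by the bicarbonate wash.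

Step 2
Reactants: 3 nonadecyl pent-4-ynoate; 4 ethylene
Product: 5 nonadecyl 4-methylidenehex-5-enoate
Conditions: second-generation Grubbs catalyst RuCl2(H2IMes)(PCy3)(=CHPh) (5 mol%), ethylene (1 atm), toluene, 80 °C
Reagents that add atoms: none
Why: Ene–yne cross-metathesis: the ruthenium methylidene adds across the terminal alkyne and the resulting vinylcarbene is turned over by ethylene, giving the 2-substituted buta-1,3-diene with the ester as a spectator; the ethylene atmosphere should suppress secondary metathesis of the diene.

Step 3
Reactants: 5 nonadecyl 4-methylidenehex-5-enoate; 6 ethynylboronic acid pinacol ester (2-ethynyl-4,4,5,5-tetramethyl-1,3,2-dioxaborolane)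
Product: 7 nonadecyl 3-[4-(4,4,5,5-tetramethyl-1,3,2-dioxaborolan-2-yl)cyclohexa-1,4-dien-1-yl]propanoate
Conditions: CoBr2(dppe) (10 mol%), Zn powder (20 mol%), ZnI2 (20 mol%), CH2Cl2, rt; 6 (1.2 equiv) added slowly
Reagents that add atoms: none
Why: Zn reduces divalent CoBr2(dppe) to a monovalent cobalt species that ZnI2 renders cationic; this centre binds diene 5 and alkyne 6, joins them by oxidative cyclisation to a trivalent allyl–alkenyl cobaltacycle and releases the carbocycle by reductive elimination. The closest known reaction type is the cobalt-catalysed neutral Diels–Alder reaction of alkynylboronic esters with unactivated 2-substituted 1,3-dienes, which tolerates esters and pinacol boronates. The six-membered ring is closed intermolecularly in a formal [4+2] mode, the C3–C4 and C5–C6 bonds both being formed at the metal, and it emerges as the skipped 1,4-diene because no hydrogen shifts. No stereocentre is created, so no stereocontrol is required. The step needs 1,4 (para) over 1,3 (meta) regiochemistry, which the lone substituent at C2 of the diene should secure inside the dppe pocket by steering the bulky boron-bearing alkyne carbon to the remote, unsubstituted vinyl terminus. It also needs cross-cycloaddition to outpace alkyne cyclotrimerisation, which slow addition of 6 in non-coordinating CH2Cl2 should ensure.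

Step 4
Reactants: 7 nonadecyl 3-[4-(4,4,5,5-tetramethyl-1,3,2-dioxaborolan-2-yl)cyclohexa-1,4-dien-1-yl]propanoate
Product: 8 nonadecyl 3-[4-(4,4,5,5-tetramethyl-1,3,2-dioxaborolan-2-yl)phenyl]propanoate
Conditions: DDQ (1.1 equiv), toluene, rt
Reagents that add atoms: none
Why: Dehydrogenative aromatisation: DDQ abstracts hydride from a doubly allylic ring CH2 and loss of a proton gives the arene, driven by aromaticity; the C–B bond and the ester are untouched under these neutral conditions.

Step 5
Reactants: 8 nonadecyl 3-[4-(4,4,5,5-tetramethyl-1,3,2-dioxaborolan-2-yl)phenyl]propanoate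
Product: 10 nonadecyl 3-(4-hydroxyphenyl)propanoate, via aryl pinacol borate 9 (not isolated)
Conditions: 30% aq. H2O2, NaHCO3, THF–H2O, 0 °C to rt; then aq. Na2S2O3
Reagents that add atoms: hydrogen peroxide, OO
Why: Ipso-oxidation of an arylboronic ester: hydroperoxide adds to boron, 1,2-migration of the aryl group from boron to oxygen gives borate 9, and hydrolysis in the aqueous medium releases the phenol; the bicarbonate buffer keeps the medium too mild to saponify the ester.

Compound list
1 | pent-4-ynoic acid | C#CCCC(=O)O | starting material
2 | nonadecan-1-ol | CCCCCCCCCCCCCCCCCCCO | starting material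
3 | nonadecyl pent-4-ynoate | CCCCCCCCCCCCCCCCCCCOC(=O)CCC#C | intermediate
4 | ethylene | C=C | starting material
5 | nonadecyl 4-methylidenehex-5-enoate | CCCCCCCCCCCCCCCCCCCOC(=O)CCC(=C)C=C | intermediate
6 | ethynylboronic acid pinacol ester (2-ethynyl-4,4,5,5-tetramethyl-1,3,2-dioxaborolane) | C#CB1OC(C)(C)C(C)(C)O1 | starting material
7 | nonadecyl 3-[4-(4,4,5,5-tetramethyl-1,3,2-dioxaborolan-2-yl)cyclohexa-1,4-dien-1-yl]propanoate | CCCCCCCCCCCCCCCCCCCOC(=O)CCC1=CCC(B2OC(C)(C)C(C)(C)O2)=CC1 | intermediate
8 | nonadecyl 3-[4-(4,4,5,5-tetramethyl-1,3,2-dioxaborolan-2-yl)phenyl]propanoate | CCCCCCCCCCCCCCCCCCCOC(=O)CCc1ccc(B2OC(C)(C)C(C)(C)O2)cc1 | intermediate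
9 | nonadecyl 3-{4-[(4,4,5,5-tetramethyl-1,3,2-dioxaborolan-2-yl)oxy]phenyl}propanoate | CCCCCCCCCCCCCCCCCCCOC(=O)CCc1ccc(OB2OC(C)(C)C(C)(C)O2)cc1 | intermediate
10 | nonadecyl 3-(4-hydroxyphenyl)propanoate | CCCCCCCCCCCCCCCCCCCOC(=O)CCc1ccc(O)cc1 | target

Total step count: 5
Longest linear sequence: 5 steps (1 → 3 → 5 → 7 → 8 → 10)

Steps most likely to fail

Step 3. The risk is erosion of para over meta regiocontrol, cyclotrimerisation of the terminal alkynylboronate, or loss of boron at the metal. The fallback sets out from alkynoate 3 and comes back to the route at target 10. It keeps the cobalt-mediated ring construction but swaps the roles of the partners. Compound 3 would serve as the alkyne and commercially available 2-(trimethylsilyloxy)buta-1,3-diene (C=CC(=C)O[Si](C)(C)C) as the diene, under CoBr2(dppe), Zn powder and ZnI2 in CH2Cl2 at rt. This pairing of a terminal alkyne with a 2-silyloxydiene is a known variant that places the oxygen para to the chain, and it should give nonadecyl 3-[4-(trimethylsilyloxy)cyclohexa-1,4-dien-1-yl]propanoate F1. DDQ in toluene at rt should aromatise this to nonadecyl 3-[4-(trimethylsilyloxy)phenyl]propanoate F2. Brief treatment with 1 M HCl in THF would then cleave the aryl silyl ether to 10 without touching the ester.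

Step 2. The risk is stalling of the ruthenium carbene through chelation by the ester carbonyl, or secondary metathesis and oligomerisation of the diene. The fallback sets out from 3 and comes back at diene 5. Markovnikov hydroiodination with HI generated in the flask (NaI, Me3SiCl, H2O, MeCN, rt) should give nonadecyl 4-iodopent-4-enoate F3. Stille coupling of this alkenyl iodide with tributyl(vinyl)stannane (PdCl2(MeCN)2, DMF, rt) would attach the vinyl group under neutral conditions and deliver 5.

Step 4. The risk is incomplete dehydrogenation, protodeboronation of the dienylboronate during handling, or hydride abstraction at an unintended position. The fallback sets out from 7 and comes back at target 10, reversing the order of oxidation and aromatisation. The alkenyl C–B bond would be oxidised first (30% aq. H2O2, NaHCO3, THF–H2O, 0 °C), and the resulting enol should tautomerise to nonadecyl 3-(4-oxocyclohex-1-en-1-yl)propanoate F4. Aerobic dehydrogenation of this cyclohexenone (Pd(OCOCF3)2, 2-(dimethylamino)pyridine, p-TsOH, O2 at 1 atm, DMSO, 80 °C) is a known conversion of cyclohexenones into phenols through divalent palladium enolates and β-hydride elimination, and it would give 10 directly.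

Further compounds
F1 | step 3 | nonadecyl 3-[4-(trimethylsilyloxy)cyclohexa-1,4-dien-1-yl]propanoate | CCCCCCCCCCCCCCCCCCCOC(=O)CCC1=CCC(O[Si](C)(C)C)=CC1
F2 | step 3 | nonadecyl 3-[4-(trimethylsilyloxy)phenyl]propanoate | CCCCCCCCCCCCCCCCCCCOC(=O)CCc1ccc(O[Si](C)(C)C)cc1
F3 | step 2 | nonadecyl 4-iodopent-4-enoate | CCCCCCCCCCCCCCCCCCCOC(=O)CCC(I)=C
F4 | step 4 | nonadecyl 3-(4-oxocyclohex-1-en-1-yl)propanoate | CCCCCCCCCCCCCCCCCCCOC(=O)CCC1=CCC(=O)CC1
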